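**Retrosynthetic overview**

1. Target ⇐ primary allylic alcohol (Appel bromination) ⇐ exocyclic dichloro enoate (ester reduction). Every C–halogen bond next to the quaternary carbon is made by electrophilic halogenation, never by substitution.
2. The second ring chloride and the alkene geometry come together from γ-chlorination of a silyl dienol ether. The enoate is the Wittig union of a 4-bromo-2-chlorocyclohexanone (fragment A) with a separately made tributylphosphorane (fragment B).
3. The chloro ketone ⇐ conjugate reduction and enolate chlorination of (S)-4-bromo-5,5-dimethylcyclohex-2-enone.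
4. The only ring is closed once, by intramolecular aldol condensation of (R)-2-bromo-3,3-dimethyl-5-oxohexanal. Its bromine comes from an organocatalytic α-bromination with a separately made dibromodienone (fragment C).
5. The keto aldehyde ⇐ Sakurai allylation of mesityl oxide, then ozonolysis.

Assumption: (2S,5S)-2,5-diphenylpyrrolidine delivers the (R)-configured α-bromo aldehyde of step 5; if the sense of induction is the opposite, the (2R,5R) antipode is used.

**Route**

Step 1
Reactants: 1 mesityl oxide (4-methylpent-3-en-2-one); 2 allyltrimethylsilane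
Product: 3 4,4-dimethylhept-6-en-2-one
Conditions: TiCl4, CH2Cl2, −78 °C; aqueous work-up
Reagents that add atoms: none
Why: Hosomi–Sakurai conjugate allylation, in which the TiCl4-activated enone is attacked at its β,β-disubstituted carbon by the allylsilane, builds the quaternary gem-dimethyl carbon (no stereocentre is formed).

Step 2
Reactants: 3 4,4-dimethylhept-6-en-2-one
Product: 5 3,3-dimethyl-5-oxohexanal, via ozonide 4 (not isolated)
Conditions: O3, CH2Cl2, −78 °C; then PPh3, −78 → 23 °C
Reagents that add atoms: ozone, O=[O+][O-]
Why: Ozonolysis of the terminal alkene with reductive work-up gives the aldehyde and leaves the ketone untouched.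

Step 3
Reactants: 6 2,6-di-tert-butylphenol
Product: 7 4-bromo-2,6-di-tert-butylphenol
Conditions: Br2 (1.0 equiv), CH2Cl2, 0 °C
Reagents that add atoms: bromine, BrBr
Why: Electrophilic aromatic bromination can only occur para to the hydroxyl group because both ortho positions carry tert-butyl groups.

Step 4
Reactants: 7 4-bromo-2,6-di-tert-butylphenol
Product: 8 4,4-dibromo-2,6-di-tert-butylcyclohexa-2,5-dien-1-one
Conditions: Br2, NaOAc, AcOH/H2O, 23 °C
Reagents that add atoms: bromine, BrBr
Why: A second electrophilic bromination at the already brominated para carbon (ipso attack) dearomatises the phenol to the dibromodienone, a mild source of electrophilic bromine.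

Step 5
Reactants: 5 3,3-dimethyl-5-oxohexanal; 8 4,4-dibromo-2,6-di-tert-butylcyclohexa-2,5-dien-1-one
Product: 10 (4S)-4-bromo-5,5-dimethylcyclohex-2-en-1-one, via bromo aldehyde 9 (not isolated)
Conditions: (2S,5S)-2,5-diphenylpyrrolidine (20 mol%), PhCO2H (20 mol%), CH2Cl2/pentane, −40 °C; then TsOH·H2O (0.5 equiv), −40 → 23 °C
Reagents that add atoms: none
Why: Organocatalytic α-bromination through the aldehyde enamine sets the bromine-bearing stereocentre under control of the C2-symmetric amine, and acid then drives the 6-enolexo intramolecular aldol condensation of the methyl ketone onto the α-bromo aldehyde to close the ring; the bromide sits between a quaternary carbon and the new alkene, so it cannot be lost by elimination.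

Step 6
Reactants: 10 (4S)-4-bromo-5,5-dimethylcyclohex-2-en-1-one
Product: 12 (2S,4S)-4-bromo-2-chloro-5,5-dimethylcyclohexan-1-one, via lithium enolate 11 (not isolated)
Conditions: LiBH(s-Bu)3, THF, −78 °C; then N-chlorosuccinimide, −78 °C; AcOH quench
Reagents that add atoms: N-chlorosuccinimide, O=C1CCC(=O)N1Cl; LiBH(s-Bu)3, [Li+].CCC(C)[BH-](C(C)CC)C(C)CC (its lithium stays only in 11)
Why: Conjugate (1,4) hydride reduction of the β-unsubstituted cyclohexenone gives a regiodefined enolate, and its electrophilic chlorination by axial attack on the half-chair with equatorial bromine places chlorine trans to bromine.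

Step 7
Reactants: 13 tributylphosphane; 14 ethyl bromoacetate
Product: 15 (2-ethoxy-2-oxoethyl)tributylphosphonium bromide
Conditions: EtOAc, 23 °C
Reagents that add atoms: none
Why: SN2 quaternisation of the phosphine by the α-bromo ester.

Step 8
Reactants: 15 (2-ethoxy-2-oxoethyl)tributylphosphonium bromide
Product: 16 ethyl (tributylphosphoranylidene)acetate
Conditions: aq. NaOH, CH2Cl2, 0 °C
Reagents that add atoms: none
Why: Deprotonation of the phosphonium salt gives the ester-stabilised ylide, which is more nucleophilic than its triphenyl analogue and so olefinates a hindered ketone at lower temperature.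

Step 9
Reactants: 12 (2S,4S)-4-bromo-2-chloro-5,5-dimethylcyclohexan-1-one; 16 ethyl (tributylphosphoranylidene)acetate
Product: 17 ethyl (2E)-2-[(2S,4S)-4-bromo-2-chloro-5,5-dimethylcyclohexylidene]acetate
Conditions: toluene, 40 °C
Reagents that add atoms: none
Why: Wittig olefination of the inductively activated α-chloro ketone under essentially neutral conditions keeps the chloride-bearing centre and gives mainly the isomer with the ester anti to the CHCl carbon (a minor 2Z isomer accompanies it); this geometry is not carried into the target.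

Step 10
Reactants: 17 ethyl (2E)-2-[(2S,4S)-4-bromo-2-chloro-5,5-dimethylcyclohexylidene]acetate
Product: 19 ethyl (2E)-2-[(2S,4S,6S)-4-bromo-2,6-dichloro-3,3-dimethylcyclohexylidene]acetate, via silyl ketene acetal 18 (not isolated)
Conditions: LiN(i-Pr)2, Me3SiCl (in situ quench), THF, −78 °C; then N-chlorosuccinimide, −78 → −20 °C
Reagents that add atoms: N-chlorosuccinimide, O=C1CCC(=O)N1Cl; chlorotrimethylsilane, C[Si](C)(C)Cl (its silyl group stays only in 18)
Why: Vinylogous (γ) deprotonation at the CH2 syn to the ester and O-silylation give a silyl dienol ether that takes up electrophilic chlorine at the γ-carbon through its s-trans conformer by axial attack, so the new chlorine enters cis to the first chlorine and trans to bromine while the ester ends on the side of the older CHCl carbon, which is the alkene geometry of the target.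

Step 11
Reactants: 19 ethyl (2E)-2-[(2S,4S,6S)-4-bromo-2,6-dichloro-3,3-dimethylcyclohexylidene]acetate
Product: 20 (2E)-2-[(2S,4S,6S)-4-bromo-2,6-dichloro-3,3-dimethylcyclohexylidene]ethan-1-ol
Conditions: i-Bu2AlH (2.2 equiv), CH2Cl2, −78 °C; aq. potassium sodium tartrate
Reagents that add atoms: none
Why: 1,2-Reduction of the α,β-unsaturated ester by i-Bu2AlH at low temperature gives the primary allylic alcohol without touching the alkyl halides, the alkene or the stereocentres.

Step 12
Reactants: 20 (2E)-2-[(2S,4S,6S)-4-bromo-2,6-dichloro-3,3-dimethylcyclohexylidene]ethan-1-ol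
Product: 21 (2S,4S,6S)-6-bromo-3-[(1E)-2-bromoethylidene]-2,4-dichloro-1,1-dimethylcyclohexane
Conditions: CBr4, PPh3, CH2Cl2, 0 °C
Reagents that add atoms: carbon tetrabromide, BrC(Br)(Br)Br
Why: Appel reaction, in which bromide displaces the alkoxyphosphonium group by SN2 at the unhindered primary allylic carbon, leaves the three ring stereocentres and the alkene geometry unchanged.

**Compound list**

1 | mesityl oxide (4-methylpent-3-en-2-one) | CC(=O)C=C(C)C | starting material
2 | allyltrimethylsilane | C=CC[Si](C)(C)C | starting material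
3 | 4,4-dimethylhept-6-en-2-one | CC(=O)CC(C)(C)CC=C | intermediate
4 | 4,4-dimethyl-5-(1,2,4-trioxolan-3-yl)pentan-2-one (secondary ozonide, racemic at the trioxolane carbon) | CC(=O)CC(C)(C)CC1OCOO1 | intermediate
5 | 3,3-dimethyl-5-oxohexanal | CC(=O)CC(C)(C)CC=O | intermediate
6 | 2,6-di-tert-butylphenol | CC(C)(C)c1cccc(C(C)(C)C)c1O | starting material
7 | 4-bromo-2,6-di-tert-butylphenol | CC(C)(C)c1cc(Br)cc(C(C)(C)C)c1O | intermediate
8 | 4,4-dibromo-2,6-di-tert-butylcyclohexa-2,5-dien-1-one | CC(C)(C)C1=CC(Br)(Br)C=C(C(C)(C)C)C1=O | intermediate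
9 | (2R)-2-bromo-3,3-dimethyl-5-oxohexanal | CC(=O)CC(C)(C)[C@@H](Br)C=O | intermediate
10 | (4S)-4-bromo-5,5-dimethylcyclohex-2-en-1-one | CC1(C)[C@@H](Br)C=CC(=O)C1 | intermediate
11 | lithium (4S)-4-bromo-5,5-dimethylcyclohex-1-en-1-olate | CC1(C)[C@@H](Br)CC=C([O-])C1.[Li+] | intermediate
12 | (2S,4S)-4-bromo-2-chloro-5,5-dimethylcyclohexan-1-one (Cl trans to Br) | CC1(C)[C@@H](Br)C[C@H](Cl)C(=O)C1 | intermediate
13 | tributylphosphane | CCCCP(CCCC)CCCC | starting material
14 | ethyl bromoacetate | CCOC(=O)CBr | starting material
15 | (2-ethoxy-2-oxoethyl)tributylphosphonium bromide | CCCC[P+](CCCC)(CCCC)CC(=O)OCC.[Br-] | intermediate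
16 | ethyl (tributylphosphoranylidene)acetate | CCCCP(CCCC)(CCCC)=CC(=O)OCC | intermediate
17 | ethyl (2E)-2-[(2S,4S)-4-bromo-2-chloro-5,5-dimethylcyclohexylidene]acetate (ester anti to the CHCl carbon; major isomer) | CC1(C)[C@@H](Br)C[C@H](Cl)/C(=C/C(=O)OCC)C1 | intermediate
18 | ({2-[(4S,6S)-4-bromo-6-chloro-3,3-dimethylcyclohex-1-en-1-yl]-1-ethoxyethenyl}oxy)trimethylsilane (ketene acetal geometry unspecified) | CC1(C)[C@@H](Br)C[C@H](Cl)C(C=C(OCC)O[Si](C)(C)C)=C1 | intermediate
19 | ethyl (2E)-2-[(2S,4S,6S)-4-bromo-2,6-dichloro-3,3-dimethylcyclohexylidene]acetate (both Cl cis to each other and trans to Br; ester cis to the CHCl carbon that bears the CH2 neighbour) | CC1(C)[C@@H](Br)C[C@H](Cl)/C(=C\C(=O)OCC)[C@@H]1Cl | intermediate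
20 | (2E)-2-[(2S,4S,6S)-4-bromo-2,6-dichloro-3,3-dimethylcyclohexylidene]ethan-1-ol | CC1(C)[C@@H](Br)C[C@H](Cl)/C(=C\CO)[C@@H]1Cl | intermediate
21 | (2S,4S,6S)-6-bromo-3-[(1E)-2-bromoethylidene]-2,4-dichloro-1,1-dimethylcyclohexane | CC1(C)[C@@H](Br)C[C@H](Cl)/C(=C\CBr)[C@@H]1Cl | target

**Step count and risks**

Total step count: 12. Longest linear sequence: 8 steps (steps 1, 2, 5, 6, 9, 10, 11, 12 from 1; the branch through steps 3 and 4 is equally long, the branch through steps 7 and 8 is 6 steps long).

Most likely to fail, first: step 5. The neopentyl aldehyde may brominate with modest enantioselectivity, and bromo aldehyde 9 can racemise through its enol before or during the acid cyclisation. The fallback sets out from 5 and comes back at 10, and takes the stereocentre from a resolution instead of a catalyst. Keto aldehyde 5 is cyclised first (TsOH·H2O, toluene, 60 °C, intramolecular aldol condensation) to the achiral enone 5,5-dimethylcyclohex-2-en-1-one F1. Wohl–Ziegler bromination (N-bromosuccinimide, dibenzoyl peroxide, PhCF3, 80 °C) at its only allylic CH2 gives racemic 4-bromo-5,5-dimethylcyclohex-2-en-1-one. Preparative chromatography on a chiral stationary phase separates 10 from its enantiomer (4R)-4-bromo-5,5-dimethylcyclohex-2-en-1-one F2, which is discarded.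

Second: step 6. Lithium enolate 11 carries a bromide on the γ-carbon and can close a cyclopropane instead of being chlorinated, and the trans selectivity of the chlorination rests on a conformational argument. The fallback sets out from 10 and comes back at 12, and avoids any metal enolate. Enone 10 is reduced by organocatalytic transfer hydrogenation (Hantzsch ester, morpholinium trifluoroacetate 20 mol%, THF, 40 °C) to (4S)-4-bromo-3,3-dimethylcyclohexan-1-one F3. Soft enolisation away from the quaternary carbon (Me3SiOTf, Et3N, CH2Cl2, 0 °C) gives the neutral silyl enol ether {[(4S)-4-bromo-5,5-dimethylcyclohex-1-en-1-yl]oxy}trimethylsilane F4. N-Chlorosuccinimide (CH2Cl2, −40 °C) chlorinates F4 axially to 12.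

Third: step 10. Chlorine may enter at the α-carbon instead of the hindered γ-carbon, the facial and geometric outcome rests on conformational arguments, and the strong base meets two alkyl halides. The fallback sets out from 17 and comes back at 19, and replaces the dienol ether chlorination by deconjugation followed by an ene-type allylic chlorination. LiN(i-Pr)2 (THF, −78 °C) gives the lithium dienolate lithium 2-[(4S,6S)-4-bromo-6-chloro-3,3-dimethylcyclohex-1-en-1-yl]-1-ethoxyethen-1-olate F5. Kinetic α-protonation (AcOH, −78 °C) gives the β,γ-unsaturated ester ethyl 2-[(4S,6S)-4-bromo-6-chloro-3,3-dimethylcyclohex-1-en-1-yl]acetate F6. Selenium-catalysed allylic chlorination (PhSeCl 10 mol%, N-chlorosuccinimide, CH2Cl2, 23 °C) puts chlorine on the ring alkene carbon next to the quaternary centre and moves the double bond back into conjugation, giving 19.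

**Further compounds**

F1 | step 5 | 5,5-dimethylcyclohex-2-en-1-one | CC1(C)CC=CC(=O)C1
F2 | step 5 | (4R)-4-bromo-5,5-dimethylcyclohex-2-en-1-one | CC1(C)[C@H](Br)C=CC(=O)C1
F3 | step 6 | (4S)-4-bromo-3,3-dimethylcyclohexan-1-one | CC1(C)[C@@H](Br)CCC(=O)C1
F4 | step 6 | {[(4S)-4-bromo-5,5-dimethylcyclohex-1-en-1-yl]oxy}trimethylsilane | CC1(C)[C@@H](Br)CC=C(O[Si](C)(C)C)C1
F5 | step 10 | lithium 2-[(4S,6S)-4-bromo-6-chloro-3,3-dimethylcyclohex-1-en-1-yl]-1-ethoxyethen-1-olate | CC1(C)[C@@H](Br)C[C@H](Cl)C(C=C([O-])OCC)=C1.[Li+]
F6 | step 10 | ethyl 2-[(4S,6S)-4-bromo-6-chloro-3,3-dimethylcyclohex-1-en-1-yl]acetate | CC1(C)[C@@H](Br)C[C@H](Cl)C(CC(=O)OCC)=C1
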